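**Retrosynthetic overview**
The resorcinol benzene ring is the only ring that is built, and it is built last: ring C1 (acetyl-bearing) and C6 (bearing the 10-phenyldecyl chain) are taken as the two sp carbons of an alk-3-yn-2-one, and C2(OH)–C3H–C4(OH)–C5H as the four-carbon backbone of a bis-silylated methyl acetoacetate dienolate whose ester carbon becomes C2.
A [4+2] union of these two pieces followed by loss of methanol gives the 1-acetyl-2,4-dioxy-6-alkyl pattern directly, with no late acylation of a preformed resorcinol.
The C20 ynone is traced back linearly: acyl–alkyne bond (alkynyllithium plus N-methoxy-N-methylamide), C(sp)–C(sp3) bond (acetylide plus primary bromide), aryl–alkyl bond (PhMgBr plus 1,10-dibromodecane under copper catalysis).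
Ring order: the terminal phenyl ring is bought; the resorcinol ring is formed in the penultimate step; the last step only frees the two phenols.

Key step: step 6

Assumption: reagents 1, 4 and 6 are bought as such; the target is achiral, so no stereocontrol is needed and the double-bond geometries of 11–13 are immaterial.

**Step 1**
Reactants: 1 phenylmagnesium bromide; 2 1,10-dibromodecane
Product: 3 (10-bromodecyl)benzene
Conditions: Li2CuCl4 (3 mol %), THF, −10 °C to rt; 2 in threefold excess, slow addition of 1; excess 2 recovered by vacuum distillation
Reagents that add atoms: none
Why: Copper-catalysed cross-coupling of an aryl Grignard reagent with a primary alkyl bromide, in which the large excess of the symmetrical dibromide makes monosubstitution statistically dominant and the product bromide is no more reactive than 2.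

**Step 2**
Reactants: 3 (10-bromodecyl)benzene; 4 lithium acetylide ethylenediamine complex
Product: 5 12-phenyldodec-1-yne
Conditions: 4 (1.5 equiv), DMSO (a little THF as cosolvent), 10 °C to rt
Reagents that add atoms: none
Why: SN2 alkylation of an acetylide by an unhindered primary bromide in a dipolar aprotic solvent, where the amine-complexed lithium acetylide is a strong carbon nucleophile and the remote phenyl ring is inert.

**Step 3**
Reactants: 5 12-phenyldodec-1-yne; 6 N-methoxy-N-methylacetamide
Product: 9 14-phenyltetradec-3-yn-2-one, via lithium acetylide 7 (not isolated), via tetrahedral lithium adduct 8 (not isolated)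
Conditions: n-BuLi (1.05 equiv), THF, −78 °C; then 6 (1.2 equiv), −78 to 0 °C; inverse quench into cold 1 M HCl
Reagents that add atoms: none
Why: Weinreb ketone synthesis, in which the alkynyllithium adds once to the amide and the chelated tetrahedral adduct persists until the acidic inverse quench, which also protonates the liberated N,O-dimethylhydroxylamine so that it cannot add in conjugate fashion to the ynone.

**Step 4**
Reactants: 10 methyl acetoacetate
Product: 11 methyl 3-(trimethylsilyloxy)but-2-enoate (E/Z mixture)
Conditions: TMSCl (1.3 equiv), Et3N (1.5 equiv), hexane, rt; filter, distil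
Reagents that add atoms: chlorotrimethylsilane, C[Si](C)(C)Cl
Why: Silyl enol ether formation by O-silylation of the enol form of a β-keto ester with TMSCl and Et3N, the conjugated enol ether being the stable product.

**Step 5**
Reactants: 11 methyl 3-(trimethylsilyloxy)but-2-enoate
Product: 13 1-methoxy-1,3-bis(trimethylsilyloxy)buta-1,3-diene, via lithium dienolate 12 (not isolated)
Conditions: LDA (LiN(i-Pr)2, 1.1 equiv), THF, −78 °C; then TMSCl, −78 to 0 °C; pentane, filter, bulb-to-bulb distillation; used fresh
Reagents that add atoms: chlorotrimethylsilane, C[Si](C)(C)Cl
Why: Kinetic γ-deprotonation of the vinylogous ester by LDA gives the extended lithium dienolate, which TMSCl traps on oxygen (silyl ketene acetal formation) to give the 1,1,3-trioxygenated diene.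

**Step 6**
Reactants: 9 14-phenyltetradec-3-yn-2-one; 13 1-methoxy-1,3-bis(trimethylsilyloxy)buta-1,3-diene
Product: 15 1-[2,4-bis(trimethylsilyloxy)-6-(10-phenyldecyl)phenyl]ethanone, via cyclohexadiene cycloadduct 14 (not isolated)
Conditions: 13 (2–3 equiv), toluene, 80–100 °C, Ar, strictly anhydrous, no Lewis acid; volatiles removed under vacuum, crude carried on without chromatography
Reagents that add atoms: none
Why: The electron-rich diene 13 and the electron-poor ynone 9 should combine in an asynchronous, normal-electron-demand Diels–Alder reaction (a stepwise Mukaiyama–Michael addition followed by closure of the allenolate onto the ketene-acetal carbon would lead to the same adduct), forming the C4(diene)–C4(ynone) and C1(diene)–C3(ynone) bonds. The closest known reaction type is the cycloaddition–aromatization of 1-alkoxy-1,3-bis(silyloxy)- and 1,1-dialkoxy-3-silyloxybutadienes with acetylenic esters and ketones to give resorcinol derivatives. The benzene ring, the only ring closed, arises by intermolecular [4+2] closure to the cyclohexa-1,4-diene 14, whose ketal carbon carries methoxide as a leaving group and whose doubly allylic CH2 lies para to it, so 1,4-elimination of methanol aromatizes it irreversibly. No stereocenter has to be controlled, since the ketal carbon of 14 and the diene geometry vanish on aromatization. The step needs regioselectivity only, and this is secured by the polarization of both partners: the CH2 terminus of 13 carries the largest HOMO coefficient and the chain-bearing β-carbon C4 of 9 the largest LUMO coefficient, which places the acetyl group next to the oxygenated former ketal carbon and the chain next to a ring CH. Omitting any Lewis acid keeps the ketone carbonyl from being attacked, and silyl groups partly lost to the liberated methanol are of no consequence because step 7 removes them all.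

**Step 7**
Reactants: 15 1-[2,4-bis(trimethylsilyloxy)-6-(10-phenyldecyl)phenyl]ethanone
Product: 16 1-[2,4-dihydroxy-6-(10-phenyldecyl)phenyl]ethanone
Conditions: 1 M HCl (cat.), THF–H2O, rt; chromatography
Reagents that add atoms: none
Why: Aryl trimethylsilyl ethers are hydrolysed rapidly by dilute aqueous acid (desilylation at oxygen), while the aryl ketone, the alkyl chain and both arenes are unaffected.

**Compound list**
1 | phenylmagnesium bromide | Br[Mg]c1ccccc1 | starting material
2 | 1,10-dibromodecane | BrCCCCCCCCCCBr | starting material
3 | (10-bromodecyl)benzene | BrCCCCCCCCCCc1ccccc1 | intermediate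
4 | lithium acetylide ethylenediamine complex | [Li]C#C.NCCN | starting material
5 | 12-phenyldodec-1-yne | C#CCCCCCCCCCCc1ccccc1 | intermediate
6 | N-methoxy-N-methylacetamide | CC(=O)N(C)OC | starting material
7 | (12-phenyldodec-1-yn-1-yl)lithium (lithium acetylide of 5, not isolated) | [Li]C#CCCCCCCCCCCc1ccccc1 | intermediate
8 | lithium 2-[methoxy(methyl)amino]-14-phenyltetradec-3-yn-2-olate (tetrahedral adduct, racemic, not isolated) | CC(O[Li])(C#CCCCCCCCCCCc1ccccc1)N(C)OC | intermediate
9 | 14-phenyltetradec-3-yn-2-one | CC(=O)C#CCCCCCCCCCCc1ccccc1 | intermediate
10 | methyl acetoacetate | COC(=O)CC(C)=O | starting material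
11 | methyl 3-(trimethylsilyloxy)but-2-enoate (E/Z mixture) | COC(=O)C=C(C)O[Si](C)(C)C | intermediate
12 | lithium 1-methoxy-3-(trimethylsilyloxy)buta-1,3-dien-1-olate (lithium dienolate, not isolated) | [Li]OC(OC)=CC(=C)O[Si](C)(C)C | intermediate
13 | 1-methoxy-1,3-bis(trimethylsilyloxy)buta-1,3-diene (C1=C2 geometry immaterial) | COC(O[Si](C)(C)C)=CC(=C)O[Si](C)(C)C | intermediate
14 | 1-[6-methoxy-2-(10-phenyldecyl)-4,6-bis(trimethylsilyloxy)cyclohexa-1,4-dien-1-yl]ethanone (cycloadduct, racemic at the ketal carbon, not isolated) | CC(=O)C1=C(CCCCCCCCCCc2ccccc2)CC(O[Si](C)(C)C)=CC1(OC)O[Si](C)(C)C | intermediate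
15 | 1-[2,4-bis(trimethylsilyloxy)-6-(10-phenyldecyl)phenyl]ethanone | CC(=O)c1c(O[Si](C)(C)C)cc(O[Si](C)(C)C)cc1CCCCCCCCCCc1ccccc1 | intermediate
16 | 1-[2,4-dihydroxy-6-(10-phenyldecyl)phenyl]ethanone | CC(=O)c1c(O)cc(O)cc1CCCCCCCCCCc1ccccc1 | target

**Step count**
Total: 7 steps. Longest linear sequence: 5 steps (steps 1, 2, 3, 6, 7); the diene arm (steps 4, 5) joins at step 6.

**Steps most likely to fail**

Step 6. The diene may be diverted into attack at the ketone carbon (1,2-addition, or a Michael/aldol closure that would build a salicylate-type ring), may be destroyed by adventitious moisture before it reacts, or the cycloaddition may be so slow that the ynone oligomerizes on heating. The fallback gives up the de novo ring construction, acylates a preformed 5-alkylresorcinol and accepts a regioisomer separation. It sets out from 3 and comes back at 16. The Grignard reagent 3,5-dimethoxyphenylmagnesium bromide F1 would be prepared from 1-bromo-3,5-dimethoxybenzene and magnesium in THF and coupled with 3 under Li2CuCl4 catalysis to give 1,3-dimethoxy-5-(10-phenyldecyl)benzene F2. Demethylation with BBr3 in CH2Cl2 should give 5-(10-phenyldecyl)benzene-1,3-diol F3. Acetylation of F3 with acetic acid and BF3·OEt2 at about 80 °C (Friedel–Crafts acylation with Fries-type equilibration) is expected to go mainly at the ring position para to one hydroxyl and flanked by the alkyl chain, which is 16. The minor isomer acylated between the two hydroxyls would be removed by chromatography, and the unactivated terminal phenyl ring should not compete.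

Step 1. Both C–Br ends of the dibromide may be substituted and the aryl Grignard may homocouple, giving nonpolar by-products that are tedious to separate from the product and the excess dibromide. The fallback replaces the symmetrical electrophile with a monofunctional one. It sets out from 1 and comes back at 3. Copper-catalysed coupling of 1 with commercial 10-bromodec-1-ene (Li2CuCl4, THF) should give dec-9-en-1-ylbenzene F4. Radical-chain anti-Markovnikov addition of HBr (HBr gas, catalytic dibenzoyl peroxide, hexane, 0 °C) would then place bromine on the terminal carbon and give 3.

Step 7. Unmasking may be incomplete: dilute acid removes only silyl groups, so if the aromatization in step 6 proceeds in part by loss of trimethylsilanol instead of methanol, a methyl group stays on the oxygen next to the acetyl group. The fallback replaces protic desilylation with chelation-directed Lewis-acid dealkylation of the whole crude. It sets out from cycloadduct 14, to the extent that it has collapsed to 1-[2-methoxy-6-(10-phenyldecyl)-4-(trimethylsilyloxy)phenyl]ethanone F5, and comes back at 16. Treatment with BCl3 in CH2Cl2 at −78 to 0 °C, where boron is held between the acetyl oxygen and the ortho methoxy group and chloride removes the methyl group, followed by aqueous work-up that also hydrolyses the boron and silicon esters, should give 16 from F5 and from 15 alike.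

**Further compounds**
F1 | step 6 | 3,5-dimethoxyphenylmagnesium bromide | COc1cc(OC)cc([Mg]Br)c1
F2 | step 6 | 1,3-dimethoxy-5-(10-phenyldecyl)benzene | COc1cc(OC)cc(CCCCCCCCCCc2ccccc2)c1
F3 | step 6 | 5-(10-phenyldecyl)benzene-1,3-diol | Oc1cc(O)cc(CCCCCCCCCCc2ccccc2)c1
F4 | step 1 | dec-9-en-1-ylbenzene | C=CCCCCCCCCc1ccccc1
F5 | step 7 | 1-[2-methoxy-6-(10-phenyldecyl)-4-(trimethylsilyloxy)phenyl]ethanone | CC(=O)c1c(OC)cc(O[Si](C)(C)C)cc1CCCCCCCCCCc1ccccc1
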